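(The runs were generated by integration for an exercise; noise was put on by code.)

At early times both runs show the left-handed substrate falling faster than the right-handed one, and at 6.00 min they read alike, left-handed 12.4% in the north-east run and 12.7% in the east run, although the east run holds twice the solid reagent.

common to all: left-handed substrate 2.0 × 10⁻⁴ M; right-handed substrate 2.0 × 10⁻⁴ M; catalyst 4.6 µM
- north-east: solid reagent 0.60 mM; the very flask that is asked about, followed so far
- east: solid reagent 1.2 mM; run made earlier
- flask: solid reagent 0.600 mM; time 20 min

- north-east (time / min: right-handed substrate / %, left-handed substrate / %, left-handed product / %): 0.500: 50.4, 48.0, 2.3; 0.833: 50.1, 45.6, 4.0; 1.50: 49.1, 41.2, 9.4; 3.00: 48.3, 29.7, 19.3; 6.00: 45.6, 12.4, 37.7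
- east (time / min: right-handed substrate / %, left-handed substrate / %, left-handed product / %): 3.00: 48.1, 30.2, 20.2; 6.00: 45.5, 12.7, 37.2; 8.00: 42.7, 5.6, 44.7; 12.0: 37.0, 0.7, 49.3; 15.0: 32.5, 0, 49.8

(each reading ± 0.3 percentage points)

- catalyst is single-handed; left-handed substrate and right-handed substrate are mirror images of each other, charged as a racemate, each of them at the stated concentration
- solid, in amounts per volume of the solution: solid reagent
- at the start none of the solid reagent is in solution

* whether the excess of right-handed substrate over left-handed substrate among what is left of the two reaches 80% by 20 min (no / yes)
* the highest excess of right-handed substrate over left-handed substrate among what is left of the two up to 20 min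

If each substrate falls in proportion to what is left of it on a shared clock, dividing one rate by the other removes time. From the north-east reading at 6.00 min:

ln(fraction of left-handed left) / ln(fraction of right-handed left) = 15.1

This ratio of logarithms is the selectivity factor; the east reading at 8.00 min gives 13.9.

The excess starts at zero and reads 23.8% at 3.00 min in the north-east run. By my reckoning it crosses 80% in the asked flask with this much left:

right-handed 42.8%, left-handed 4.76%

The east run reads 42.7% right-handed at 8.00 min, so the crossing lies close by. Reaching it consumes 0.210 mM of substrate, less than the 0.600 mM of solid reagent if one is used per substrate. Extending the east run's last slope puts right-handed substrate near 25.0% at 20 min, where the curve flattens at an excess of >99.9%.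

The forecast says yes, with a top of 99.9% (97% to 100%), reasoning “Halving the solid therefore changes nothing while solid remains”; my top is slightly higher, inside that range.

The flask gives yes and a top of >99.9%.

    partner + catalyst + left-handed substrate → catalyst + left-handed product (k = 3.60 × 10⁷ L² mol⁻² s⁻¹)
    partner + catalyst + right-handed substrate → catalyst + right-handed product (k = 2.50 × 10⁶ L² mol⁻² s⁻¹)
    solid reagent ⇌ partner, rate k3*(cs3 - [partner]) while solid is left; crystals form when [partner] > cs3 (solubility = 0.0840 mM, k = 0.0100 s⁻¹)
    partner ⇌ dormant form (K = 0.390, k = 0.0290 s⁻¹)

The asked flask reaches 80% at 8.33 min, with 42.4% right-handed substrate left. At 20.0 min it holds 24.9% right-handed substrate, for which the ratio of the two rate constants, 14.4, gives 0.00224% left-handed. In the east run, the selectivity factor read from the north-east run, 15.1, turns 32.5% right-handed at 15.0 min into an estimated 0.0736% left-handed, below the scatter of 0.3 percentage points, and the reading there is 0%.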